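**Plan** (furanone numbering: O1, C2 carbonyl, C3, C4–Br, C5, exocyclic C6; C1' is the acetoxy-bearing side-chain carbon)
1. Retrosynthesis: C6–Br is traced back to C6–SiMe3; then O1–C5 and C4–C5 are cut in one event, a formal (3+2) annulation of a 3,3-dibromoacrylic acid with ethynyltrimethylsilane.
2. Further cuts: the CBr2 carbon (C4) comes from an α-keto ester by Ramirez olefination, the ketone from an acrylate CH2 by ozonolysis, and C3–C1' from a Morita–Baylis–Hillman reaction of butanal.
3. Enabling feature: in ring O1–C2–C3–C4–C5 the carboxyl carbon C2 and C5 sit cis on the tetrasubstituted C3=C4 bond, and C5=C6 is an alkyne in disguise; with two bromines on C4 the open precursor has no alkene geometry to set, and the carboxylate lies next to one of them.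
4. Forward order: the chain is assembled in steps 1–5, the only ring is formed in step 6, and bromine replaces silicon on C6 in step 7.
5. Stereochemistry: C1' (R) is set by β-isocupreidine catalysis in step 1 and carried through unchanged; the Z exocyclic alkene arises from anti addition of oxygen and hydrogen to the alkyne in step 6 and is kept in step 7.
6. Helpers: the hexafluoroisopropyl ester activates the acrylate and is removed in step 5; SiMe3 steers the ring closure to C5 and is exchanged for Br in step 7.

Key step: step 6

Assumption: β-isocupreidine is taken to give the R carbinol from butanal, as it does with other aliphatic aldehydes; if the sense were opposite, the quinine-derived α-isocupreine would be used instead.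

Step 1
Reactants: 1 butanal; 2 1,1,1,3,3,3-hexafluoropropan-2-yl acrylate
Product: 3 1,1,1,3,3,3-hexafluoropropan-2-yl (3R)-3-hydroxy-2-methylidenehexanoate
Conditions: β-isocupreidine (10 mol%), DMF, −55 °C
Reagents that add atoms: none
Why: Asymmetric Morita–Baylis–Hillman reaction, in which the quinuclidine nitrogen adds to the activated acrylate, the ammonium enolate attacks butanal, and the catalyst's phenolic OH hydrogen-bonds the alkoxide so that only the betaine leading to the R alcohol eliminates quickly, which sets C1'.

Step 2
Reactants: 3 1,1,1,3,3,3-hexafluoropropan-2-yl (3R)-3-hydroxy-2-methylidenehexanoate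
Product: 4 1,1,1,3,3,3-hexafluoropropan-2-yl (3R)-3-acetoxy-2-methylidenehexanoate
Conditions: Ac2O, pyridine, CH2Cl2, 0 °C to rt
Reagents that add atoms: acetic anhydride, CC(=O)OC(C)=O
Why: Pyridine-mediated acetylation of the secondary alcohol without a strongly nucleophilic amine catalyst should avoid SN2' transposition of the allylic acetate and retains the configuration at C1'.

Step 3
Reactants: 4 1,1,1,3,3,3-hexafluoropropan-2-yl (3R)-3-acetoxy-2-methylidenehexanoate
Product: 6 1,1,1,3,3,3-hexafluoropropan-2-yl (3R)-3-acetoxy-2-oxohexanoate, via secondary ozonide 5 (not isolated)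
Conditions: O3, CH2Cl2, −78 °C; then Me2S, −78 °C to rt
Reagents that add atoms: ozone, [O-][O+]=O
Why: Ozonolysis with reductive work-up (Criegee mechanism) cleaves the only C=C bond, the 1,1-disubstituted acrylate alkene, to the α-keto ester under non-basic conditions that should leave the α-acetoxy stereocentre intact.

Step 4
Reactants: 6 1,1,1,3,3,3-hexafluoropropan-2-yl (3R)-3-acetoxy-2-oxohexanoate
Product: 7 1,1,1,3,3,3-hexafluoropropan-2-yl (3R)-3-acetoxy-2-(dibromomethylidene)hexanoate
Conditions: CBr4 (2 equiv), PPh3 (4 equiv), CH2Cl2, 0 °C
Reagents that add atoms: tetrabromomethane, BrC(Br)(Br)Br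
Why: Ramirez dibromoolefination (first stage of the Corey–Fuchs sequence), in which the weakly basic ylide Ph3P=CBr2 undergoes a Wittig reaction at the highly electrophilic ketone of the 1,2-dicarbonyl unit and gives a geminal dibromoalkene with no alkene geometry to control.

Step 5
Reactants: 7 1,1,1,3,3,3-hexafluoropropan-2-yl (3R)-3-acetoxy-2-(dibromomethylidene)hexanoate
Product: 8 (3R)-3-acetoxy-2-(dibromomethylidene)hexanoic acid
Conditions: LiOH (1.05 equiv), THF/H2O, 0 °C; then HCl (aq) to pH 2
Reagents that add atoms: lithium hydroxide, [Li+].[OH-]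
Why: Saponification of an activated ester, in which hexafluoroisopropoxide (conjugate acid pKa about 9) is a far better leaving group than a secondary alkoxide, so one equivalent of hydroxide at 0 °C should cleave the ester and spare the acetate.

Step 6
Reactants: 8 (3R)-3-acetoxy-2-(dibromomethylidene)hexanoic acid; 9 ethynyltrimethylsilane
Product: 11 (1R)-1-{4-bromo-2-oxo-5-[(Z)-(trimethylsilyl)methylidene]-2,5-dihydrofuran-3-yl}butyl acetate, via silyl enynoic acid 10 (not isolated)
Conditions: PdCl2(PPh3)2 (5 mol%), CuI (10 mol%), Et3N (3 equiv), MeCN, rt; 9 (0.95 equiv) added slowly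
Reagents that add atoms: none
Why: Site-selective domino Sonogashira coupling/lactonisation, a formal (3+2) annulation of the O=C–C3=C4–Br unit with the alkyne, modelled on the known tandem coupling–cyclisation of (Z)-3-haloacrylic acids with terminal alkynes. Zerovalent palladium inserts into the C4–Br bond cis to the carboxylate, transmetalation from the copper acetylide and reductive elimination give enynoic acid 10, and its carboxylate oxygen then adds across the metal-activated triple bond to form the O1–C5 bond. The ring closes in the 5-exo-dig mode, since the 6-endo-dig path to a 2-pyranone would put oxygen on the silicon-bearing carbon whereas attack at C5 builds positive charge β to silicon. No new stereocentre arises, and the exocyclic alkene should be Z because oxygen and hydrogen add anti across the alkyne (trans oxymetalation, then protodemetalation with retention). The selectivity needed is between the two geminal bromines: the carboxylate directs oxidative addition to the cis bromine and the bulkier 1-acetoxybutyl group shields the other, while a slight deficit of alkyne limits a second coupling at the remaining, more hindered C4–Br. The acetate-bearing centre C1' is not involved.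

Step 7
Reactants: 11 (1R)-1-{4-bromo-2-oxo-5-[(Z)-(trimethylsilyl)methylidene]-2,5-dihydrofuran-3-yl}butyl acetate
Product: 12 (1R)-1-{4-bromo-5-[(Z)-bromomethylidene]-2-oxo-2,5-dihydrofuran-3-yl}butyl acetate
Conditions: NBS (1.1 equiv), MeCN, 0 °C to rt, dark
Reagents that add atoms: N-bromosuccinimide, O=C1CCC(=O)N1Br
Why: Electrophilic ipso-bromodesilylation of a vinylsilane, in which Br+ attacks C6, the cation at C5 is stabilised by the ring oxygen and the β-silicon, and loss of the silyl group should give the vinyl bromide with retention; the Z isomer is also expected to be the more stable one because the E isomer would press the C6 bromine against the C4 bromine.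

**Compound list**
1 | butanal | CCCC=O | starting material
2 | 1,1,1,3,3,3-hexafluoropropan-2-yl acrylate | C=CC(=O)OC(C(F)(F)F)C(F)(F)F | starting material
3 | 1,1,1,3,3,3-hexafluoropropan-2-yl (3R)-3-hydroxy-2-methylidenehexanoate | CCC[C@@H](O)C(=C)C(=O)OC(C(F)(F)F)C(F)(F)F | intermediate
4 | 1,1,1,3,3,3-hexafluoropropan-2-yl (3R)-3-acetoxy-2-methylidenehexanoate | CCC[C@@H](OC(C)=O)C(=C)C(=O)OC(C(F)(F)F)C(F)(F)F | intermediate
5 | secondary ozonide of 4, 1,1,1,3,3,3-hexafluoropropan-2-yl 3-[(1R)-1-acetoxybutyl]-1,2,4-trioxolane-3-carboxylate, either configuration at the ring carbon (not isolated) | CCC[C@@H](OC(C)=O)C1(OCOO1)C(=O)OC(C(F)(F)F)C(F)(F)F | intermediate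
6 | 1,1,1,3,3,3-hexafluoropropan-2-yl (3R)-3-acetoxy-2-oxohexanoate | CCC[C@@H](OC(C)=O)C(=O)C(=O)OC(C(F)(F)F)C(F)(F)F | intermediate
7 | 1,1,1,3,3,3-hexafluoropropan-2-yl (3R)-3-acetoxy-2-(dibromomethylidene)hexanoate | CCC[C@@H](OC(C)=O)C(=C(Br)Br)C(=O)OC(C(F)(F)F)C(F)(F)F | intermediate
8 | (3R)-3-acetoxy-2-(dibromomethylidene)hexanoic acid | CCC[C@@H](OC(C)=O)C(=C(Br)Br)C(=O)O | intermediate
9 | ethynyltrimethylsilane | C#C[Si](C)(C)C | starting material
10 | (2E)-2-[(1R)-1-acetoxybutyl]-3-bromo-5-(trimethylsilyl)pent-2-en-4-ynoic acid, carboxyl and alkynyl groups cis (not isolated) | CCC[C@@H](OC(C)=O)/C(C(=O)O)=C(\Br)C#C[Si](C)(C)C | intermediate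
11 | (1R)-1-{4-bromo-2-oxo-5-[(Z)-(trimethylsilyl)methylidene]-2,5-dihydrofuran-3-yl}butyl acetate | CCC[C@@H](OC(C)=O)C1=C(Br)/C(=C/[Si](C)(C)C)OC1=O | intermediate
12 | (1R)-1-{4-bromo-5-[(Z)-bromomethylidene]-2-oxo-2,5-dihydrofuran-3-yl}butyl acetate | CCC[C@@H](OC(C)=O)C1=C(Br)/C(=C/Br)OC1=O | target

**Count and risks**
Total step count: 7. Longest linear sequence: 7 steps (from butanal 1 to 12).

Steps most likely to fail:

Step 6. What may go wrong: oxidative addition at the bromine trans to the carboxylate (poor site selectivity), a second coupling at the remaining C4–Br, or ionisation of the allylic acetate by zerovalent palladium. Fallback: the C–C coupling is separated from the ring closure and the two bromines are told apart on the ester, where isomers can still be separated. Setting out from 7, a trans-selective Negishi monoalkynylation of the 1,1-dibromoalkene ((trimethylsilylethynyl)zinc chloride, PdCl2(DPEphos), THF, 0 °C) should replace the bromine trans to the bulkier 1-acetoxybutyl group and give 1,1,1,3,3,3-hexafluoropropan-2-yl (2E)-2-[(1R)-1-acetoxybutyl]-3-bromo-5-(trimethylsilyl)pent-2-en-4-ynoate F1. Ester cleavage as in step 5 should then give acid 10, now isolated, and AgNO3 (10 mol%) in acetone should close the ring by 5-exo-dig cycloisomerisation, which comes back to the route at 11.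

Step 7. What may go wrong: loss of alkene geometry by rotation in the β-silyl cation, or addition of bromine without loss of silicon. Fallback: bromine is brought onto C6 by addition–elimination instead of ipso substitution. Setting out from 11, protodesilylation with CF3CO2H in CH2Cl2 at 0 °C should give (1R)-1-(4-bromo-5-methylidene-2-oxo-2,5-dihydrofuran-3-yl)butyl acetate F2. Addition of Br2 (CH2Cl2, 0 °C) to the exocyclic enol-ester alkene should give (1R)-1-[4,5-dibromo-5-(bromomethyl)-2-oxo-2,5-dihydrofuran-3-yl]butyl acetate F3. Dehydrobromination with 1,4-diazabicyclo[2.2.2]octane in CH2Cl2 should then deliver the more stable Z bromomethylidene compound, which comes back to the route at 12.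

Step 5. What may go wrong: competing cleavage of the acetate, or addition–elimination of hydroxide at the dibromomethylidene carbon. Fallback: the acid is released by fluoride attack at silicon instead of hydroxide attack at a carbonyl. Setting out from 6, alcoholysis of the activated ester with 2-(trimethylsilyl)ethanol (pyridine, CH2Cl2, rt) should give 2-(trimethylsilyl)ethyl (3R)-3-acetoxy-2-oxohexanoate F4. Ramirez olefination as in step 4 should give 2-(trimethylsilyl)ethyl (3R)-3-acetoxy-2-(dibromomethylidene)hexanoate F5. Tetrabutylammonium fluoride buffered with AcOH (THF, 0 °C) should then fragment the silylethyl ester, which comes back to the route at 8.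

Further compounds
F1 | step 6 | 1,1,1,3,3,3-hexafluoropropan-2-yl (2E)-2-[(1R)-1-acetoxybutyl]-3-bromo-5-(trimethylsilyl)pent-2-en-4-ynoate | CCC[C@@H](OC(C)=O)/C(C(=O)OC(C(F)(F)F)C(F)(F)F)=C(\Br)C#C[Si](C)(C)C
F2 | step 7 | (1R)-1-(4-bromo-5-methylidene-2-oxo-2,5-dihydrofuran-3-yl)butyl acetate | CCC[C@@H](OC(C)=O)C1=C(Br)C(=C)OC1=O
F3 | step 7 | (1R)-1-[4,5-dibromo-5-(bromomethyl)-2-oxo-2,5-dihydrofuran-3-yl]butyl acetate, either configuration at C5 | CCC[C@@H](OC(C)=O)C1=C(Br)C(Br)(CBr)OC1=O
F4 | step 5 | 2-(trimethylsilyl)ethyl (3R)-3-acetoxy-2-oxohexanoate | CCC[C@@H](OC(C)=O)C(=O)C(=O)OCC[Si](C)(C)C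
F5 | step 5 | 2-(trimethylsilyl)ethyl (3R)-3-acetoxy-2-(dibromomethylidene)hexanoate | CCC[C@@H](OC(C)=O)C(=C(Br)Br)C(=O)OCC[Si](C)(C)C
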